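At early times a molecule of starting material has two partners: reagent, which gives target, and second substrate, which gives cross product.

| flask | starting material | reagent | second substrate | temperature | remark | time |
|---|---|---|---|---|---|---|
| dusk | 0.50 M | 0.65 M | 1.7 M | 0 °C | run made earlier |  |
| autumn | 0.50 M | 1.3 M | 2.5 M | 20 °C | run made earlier |  |
| west | 0.50 M | 0.650 M | 2.50 M | 35 °C |  | 3.0 h |
| east | 0.50 M | 0.650 M | 2.50 M | 5 °C |  | 3.0 h |
| south-west | 0.50 M | 0.650 M | 2.50 M | 20 °C |  | 3.0 h |

- dusk (time / h: target / %, starting material / %): 5.00: 54, 3; 12.0: 58, 0; 15.0: 56, 1; 25.0: 51, 0
- autumn (time / h: target / %, starting material / %): 0.500: 68, 5; 1.33: 64, 4; 3.00: 52, 0; 8.00: 35, 0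

(scatter of a reading: 2 percentage points)

* which flask leads in amount of target, in percent of the starting material charged ("all alike" within 1.5 percentage points) (west / east / south-west / all alike)
* how much target is there at the end, in percent of the starting material charged: west
* how much target is there at the end, in percent of the starting material charged: east
* how much target is there at the end, in percent of the starting material charged: south-west

**What do those two rates share?**
[starting material]. Dividing the rate to target by the rate to cross product cancels it, and time drops out too. What remains is a constant times [reagent]/[second substrate].

**Read the constant.**
Dusk at 12.0 h shows target 58% and starting material 0%, and I read the missing 42.0% as cross product. Dividing target over cross product by the charged ratio 0.382 gives 3.61. That is my split factor, the target made per cross product at equal [reagent] and [second substrate]: a selectivity factor, reckoned on charges and read from scattered numbers.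

**Autumn at 0.500 h gives 4.84. Why not use that?**
[reagent] falls during a run, and I reckon on charges. Dusk has the reagent charge of the new flasks, while autumn has twice that. The factor's dependence on temperature stays untested.

**The new flasks?**
Their charged ratio is 0.260, so target to cross product comes to 0.939. I reckon the pool, target plus isomer of the product, at 48.4% in each flask once its starting material has reacted.

**And the loss from that pool to isomer?**
Autumn's target falls from 68% to 35%, a fade of 0.0886 /h. Dusk gives 0.00989 /h, but that is a weak reading: a fall of 7 percentage points against a scatter of 2 points. Pool times exp(−fade × time) gives south-west 37.1%. East, at 5 °C but on the fade of dusk at 0 °C, gets 47.0%. West, with the same factor per degree carried up to 0.458 /h, gets 12.2%. In my reckoning east leads.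

The forecast, holding that “the ratio is worse than both earlier runs”, named east and gave 20% for west and 42% for south-west, each above my figure, with 47% for east.

The flasks give 8.74% in west, 48.1% in east and 37.1% in south-west, and east leads.

    starting material + reagent → target (k = 0.310 /M/min, Ea = 58.0 kJ/mol)
    second substrate + reagent → second product (k = 0.0470 /M/min, Ea = 74.0 kJ/mol)
    starting material + second substrate → cross product (k = 0.0430 /M/min, Ea = 54.0 kJ/mol)
    target ⇌ isomer of the product (K = 14.0, k = 0.0110 /min, Ea = 91.0 kJ/mol, ΔH = 27.0 kJ/mol)
    (constants at 35 °C)

West ends with target 8.74% and isomer 39.0%, a pool of 47.7% against my 48.4%, while my west target stood 3.5 points high. A neighbour of west is charged with 1.0 M of second substrate, its other charges held. The split factor gives it target to cross product of 2.35, a pool of 70.1%. After 3.00 h that neighbour holds target 13.3% and isomer 57.7%, together 71.0%, with cross product 29.0%.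

(All runs come from a simulation with constants of no real substance, noise included.)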